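The constants used here were chosen freely, and the outcome is calculated.

- Violet and amber each start with 0.10 M of first end groups, violet with 0.950 equiv of second end groups and amber with 1.20 equiv, and each first end group that reacts uses up one second end group, whether it goes to links or to rings.

| setting | violet | amber |
|---|---|---|
| first end groups | 0.10 M | 0.10 M |
| second end groups | 0.950 equiv | 1.20 equiv |
| time | 50 min | 50 min |

    first end groups + second end groups → links (k1 = 0.12 M⁻¹ s⁻¹)
    first end groups + links ⇌ idle adduct, settled at all times (K2 = 21 M⁻¹)
    first end groups + second end groups → rings, rate k3*[first end groups] as long as [second end groups] is above zero (k3 = 0.0058 s⁻¹)

- a species is counted by the first end groups in it: one idle adduct counts as two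
- amounts and yields of links count idle adduct too
- in an amount of links, one idle adduct counts as one links
- run time (violet): 50 min

- which of the two there is more of at the end, violet (rings / links)
- which of the two there is more of at the end, amber (rings / links)
- links at the end, in percent of the first end groups charged, violet
- links at the end, in percent of the first end groups charged, amber

- I compared the two rates at one moment. With A and B the free first and second end groups, and kL and kR the constants of the link and ring steps, links form at kL[A][B] and rings at kR[A]. [A] cancels, so the ratio of links to rings being made is kL[B]/kR, a selectivity factor that falls as B is used.
- I folded the givens into one number, N = kL·C/kR, with C the charge of first end groups, and it came to 2.07: the link-to-ring ratio if B stood at C.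
- Let s and e be B per C at the start and finish. Summing the drifting ratio gives links, as a share of C, of (s − e) − ln[(1 + N·s)/(1 + N·e)]/N.
- One number was not enough: N was 2.07 in both flasks, since C was 0.10 M in each. The equivalents told me the limiting reagent. In violet, with 0.950 equiv, it was second end groups, so e was zero, giving 42.5% links and 52.5% rings. In amber, with 1.20 equiv, it was first end groups, giving 56.4% links and 43.6% rings.
- I took both runs as finished, since the ring step's time 1/kR, 2.87 min, is short beside the 50 min run.
- The forecast gave rings for violet and links for amber, with links at 42.4% (41.5% to 43.5%) and 56.4% (55% to 57.5%), a split “which favours links early and rings as second end groups fall”.
- Violet ended with 42.5% links and 52.5% rings, amber with 56.4% links and 43.6% rings.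
- Violet's ratio N·s began at 1.97 and its second end groups ended at 0%, while amber's ratio stopped at 0.414 with 17% of its second end groups left. A neighbour of violet, charged with 0.17 M of first end groups at the same equivalents, had N of 3.52, larger than violet's, and the same sum gave 53.3% links. That neighbour ended with more links than rings, 53.3% against 41.7%.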